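**Retrosynthetic overview**

1. Feature: the dihydrofuran O1–C2–C3–C3a–C7a fused to ring B carries ring C on C2 and CH2OH on C3 on the same face (2S,3S), which is the contra-thermodynamic cis form. Read from the SMILES, the furofuran has H-1, H-3a, H-4 and H-6a all cis, so rings A and B are both endo, and that is contra-thermodynamic as well.
2. Last ring: the C2–C3 bond is cut to a carbenoid carbon on C3a (an aryldiazoacetate) and the CH2 of a ring-C benzyl ether on the C7a oxygen. The forward reaction is a 1,5 C–H insertion with a chiral dirhodium carboxylate, followed only by ester reduction and desilylation.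
3. The diazoacetate comes from a Claisen-derived allyl group by cleavage, oxidation, esterification and diazo transfer.
4. Furofuran: each Ar–CH bond is cut to an aryllithium plus a lactone carbonyl. Each hemiketal is reduced by Et3SiH/BF3·OEt2 from the convex face, which places the aryl group endo. The linchpin is a C2-symmetric bis-lactone made from succinyl chloride by two auxiliary-controlled benzyloxymethylations.
5. Ring order: the two lactone rings form together, then the tetrahydrofuran on the ring-A side, then the tetrahydrofuran on the ring-B side, and the dihydrobenzofuran last.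

Key step: step 18

Assumption: the sense of induction is carried over from the parent methyl 2-(2-benzyloxyphenyl)-2-diazoacetates, where the S-configured phthaloyl-tert-leucinate catalyst leads to (2R,3S) cis esters. The (2S,3R) ester needed here therefore calls for Rh2(R-PTTL)4 (from D-tert-leucine), and this is to be confirmed on a simple bromo model before the full substrate is committed.

**Step 1**
Reactants: 1 (R)-4-benzyl-1,3-oxazolidin-2-one (2 equiv); 2 succinyl chloride
Product: 4 1,4-bis[(4R)-4-benzyl-2-oxo-1,3-oxazolidin-3-yl]butane-1,4-dione, via N-lithio oxazolidinone 3 (not isolated)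
Conditions: n-BuLi, THF, −78 °C; then 2, −78 °C to 0 °C
Reagents that add atoms: none
Why: N-acylation of the lithiated Evans auxiliary at both acyl chloride groups should give the C2-symmetric bis-imide, and no stereocentre is formed.

**Step 2**
Reactants: 4 bis-imide
Product: 6 (2S,3S)-2,3-bis[(benzyloxy)methyl]-1,4-bis[(4R)-4-benzyl-2-oxo-1,3-oxazolidin-3-yl]butane-1,4-dione, via mono(benzyloxymethyl) bis-imide 5 (not isolated)
Conditions: TiCl4 (1.1 equiv), iPr2NEt (1.15 equiv), CH2Cl2, 0 °C, then BnOCH2Cl; second identical charge of the three reagents in the same flask, 0 °C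
Reagents that add atoms: benzyl chloromethyl ether ClCOCc1ccccc1
Why: In this Evans titanium-enolate alkylation each chelated Z-enolate, generated one imide at a time so that no oxidisable bis-enolate arises, should be attacked on the face opposite the benzyl group of its own (R)-auxiliary, which sets both new centres S (the C2-symmetric isomer), while allylic 1,3-strain keeps the alkylated α-carbon from being enolised again.

**Step 3**
Reactants: 6 bis(benzyloxymethyl) bis-imide
Product: 8 (3aS,6aS)-tetrahydrofuro[3,4-c]furan-1,4-dione (cis-fused C2-symmetric bis-lactone), via dihydroxy bis-imide 7 (not isolated)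
Conditions: H2 (1 atm), Pd(OH)2/C, EtOAc, rt; then p-TsOH·H2O (cat.), toluene, 80 °C
Reagents that add atoms: none
Why: Benzyl ether hydrogenolysis followed by a double 5-exo-trig lactonisation of each primary alcohol onto the distal imide carbonyl expels both auxiliaries, the S,S diol is the isomer able to close twice to a cis-fused bicycle, and no stereocentre is touched under the acidic, non-enolising conditions.

**Step 4**
Reactants: 9 4-bromo-2-methoxyphenol
Product: 10 (4-bromo-2-methoxyphenoxy)triisopropylsilane
Conditions: TIPSCl, imidazole, DMF, rt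
Reagents that add atoms: chlorotriisopropylsilane CC(C)[Si](Cl)(C(C)C)C(C)C
Why: Phenol silylation with TIPS is chosen because the aryl silyl ethers must later survive n-BuLi, cold BF3·OEt2 and DBU.

**Step 5**
Reactants: 10 ring-A aryl bromide; 8 bis-lactone (1.5 equiv)
Product: 12 (3aS,6aS)-4-hydroxy-4-[3-methoxy-4-(triisopropylsilyloxy)phenyl]tetrahydro-1H,3H-furo[3,4-c]furan-1-one (hemiketal, anomeric mixture in equilibrium with its hydroxy ketone; used crude), via ring-A aryllithium 11 (not isolated)
Conditions: n-BuLi, THF, −78 °C; cannulated slowly into 8, THF, −78 °C; AcOH quench at −78 °C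
Reagents that add atoms: none
Why: Bromine–lithium exchange is followed by 1,2-addition to a lactone whose tetrahedral lithium alkoxide persists at −78 °C, the two carbonyl groups are homotopic so mono-addition gives one compound, and excess 8, inverse addition and the cold acidic quench hold back double addition and enolisation.

**Step 6**
Reactants: 12 hemiketal
Product: 13 (3aS,4S,6aS)-4-[3-methoxy-4-(triisopropylsilyloxy)phenyl]tetrahydro-1H,3H-furo[3,4-c]furan-1-one (ring A endo; H-3a, H-4, H-6a all cis)
Conditions: Et3SiH, BF3·OEt2, CH2Cl2, −78 °C; aq NaHCO3 quench at −78 °C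
Reagents that add atoms: none
Why: In this ionic hemiketal reduction BF3·OEt2 forms the aryl-stabilised bicyclic oxocarbenium ion and Et3SiH should deliver hydride to its convex face (the face of the bridgehead hydrogens), so the new H-4 is cis to H-3a and H-6a and ring A ends up endo (4S).

**Step 7**
Reactants: 14 vanillin
Product: 15 3-methoxy-4-(triisopropylsilyloxy)benzaldehyde
Conditions: TIPSCl, imidazole, DMF, rt
Reagents that add atoms: chlorotriisopropylsilane CC(C)[Si](Cl)(C(C)C)C(C)C
Why: This is a standard phenol silylation, and the aldehyde is unaffected.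

**Step 8**
Reactants: 15 silylated vanillin
Product: 16 [3-methoxy-4-(triisopropylsilyloxy)phenyl]methanol
Conditions: NaBH4, MeOH, 0 °C
Reagents that add atoms: none
Why: Borohydride reduction of the aldehyde gives the ring-C benzyl alcohol and leaves the aryl silyl ether intact.

**Step 9**
Reactants: 9 4-bromo-2-methoxyphenol
Product: 17 1-(allyloxy)-4-bromo-2-methoxybenzene
Conditions: allyl bromide, K2CO3, acetone, reflux
Reagents that add atoms: allyl bromide C=CCBr
Why: This is a Williamson O-allylation of the phenoxide.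

**Step 10**
Reactants: 17 allyl aryl ether
Product: 18 2-allyl-4-bromo-6-methoxyphenol
Conditions: N,N-diethylaniline, 200 °C
Reagents that add atoms: none
Why: In this aromatic Claisen rearrangement ([3,3] shift, then tautomerisation) only one ortho position is free, so the allyl group lands next to the phenol oxygen and meta to bromine.

**Step 11**
Reactants: 18 allyl bromophenol; 16 ring-C benzyl alcohol
Product: 19 1-allyl-5-bromo-3-methoxy-2-{[3-methoxy-4-(triisopropylsilyloxy)phenyl]methoxy}benzene
Conditions: PPh3, DIAD, THF, 0 °C to rt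
Reagents that add atoms: none
Why: Mitsunobu etherification under neutral conditions avoids both a labile electron-rich benzyl halide and phenoxide-induced silyl migration.

**Step 12**
Reactants: 19 ring-B/C aryl bromide; 13 ring-A furofuranone
Product: 21 (1S,3aS,6aS)-configured hemiketal, that is furofuran 22 with OH in place of H on the ring-B benzylic carbon C4 (anomeric mixture, used crude), via ring-B aryllithium 20 (not isolated)
Conditions: n-BuLi, THF, −78 °C; then 13, −78 °C; AcOH quench at −78 °C
Reagents that add atoms: none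
Why: Bromine–lithium exchange at −78 °C outruns deprotonation of the allylic and benzylic CH2 groups, and 1,2-addition to the lactone stops at the stable tetrahedral alkoxide without touching the three existing stereocentres.

**Step 13**
Reactants: 21 hemiketal
Product: 22 (1S,3aS,4S,6aS)-1-[3-methoxy-4-(triisopropylsilyloxy)phenyl]-4-(3-allyl-5-methoxy-4-{[3-methoxy-4-(triisopropylsilyloxy)phenyl]methoxy}phenyl)tetrahydro-1H,3H-furo[3,4-c]furan (rings A and B both endo)
Conditions: Et3SiH, BF3·OEt2, CH2Cl2, −78 °C; aq NaHCO3 quench at −78 °C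
Reagents that add atoms: none
Why: In this ionic hemiketal reduction the concave face of the oxocarbenium ion is closed by the bicycle and by endo ring A, so hydride should enter from the convex face and set C4 as S with ring B endo, while the tertiary hemiketal ionises far more readily at −78 °C than the benzyl aryl ether or the finished benzylic C–O bonds.

**Step 14**
Reactants: 22 allyl furofuran
Product: 24 arylacetaldehyde (22 with CH2CHO in place of allyl), via vicinal diol 23 (not isolated)
Conditions: OsO4 (cat.), NaIO4, 2,6-lutidine, dioxane/H2O, rt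
Reagents that add atoms: osmium tetroxide O=[Os](=O)(=O)=O; sodium periodate [Na+].[O-]I(=O)(=O)=O
Why: Lemieux–Johnson oxidation acts on the terminal alkene, which is the only C=C bond, and the lutidine buffer protects the acid-labile endo,endo furofuran.

**Step 15**
Reactants: 24 arylacetaldehyde
Product: 25 arylacetic acid (22 with CH2CO2H in place of allyl)
Conditions: NaClO2, NaH2PO4, 2-methyl-2-butene, t-BuOH/H2O, 0 °C to rt
Reagents that add atoms: sodium chlorite [Na+].[O-]Cl=O
Why: Pinnick oxidation is used with a large excess of alkene scavenger, which removes hypochlorous acid before it can chlorinate the electron-rich rings.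

**Step 16**
Reactants: 25 arylacetic acid
Product: 26 methyl arylacetate (22 with CH2CO2Me in place of allyl)
Conditions: TMSCHN2, toluene/MeOH, 0 °C
Reagents that add atoms: (trimethylsilyl)diazomethane C[Si](C)(C)C=[N+]=[N-]
Why: Neutral O-methylation of the carboxylic acid by a diazoalkane spares the silyl ethers and the benzylic ethers.

**Step 17**
Reactants: 26 methyl arylacetate
Product: 27 methyl 2-diazo-2-(3-methoxy-2-{[3-methoxy-4-(triisopropylsilyloxy)phenyl]methoxy}-5-{(1S,3aS,4S,6aS)-4-[3-methoxy-4-(triisopropylsilyloxy)phenyl]tetrahydro-1H,3H-furo[3,4-c]furan-1-yl}phenyl)acetate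
Conditions: p-ABSA, DBU, MeCN, 0 °C to rt
Reagents that add atoms: 4-acetamidobenzenesulfonyl azide CC(=O)Nc1ccc(cc1)S(=O)(=O)N=[N+]=[N-]
Why: In this Regitz diazo transfer the arylacetate enolate formed by DBU attacks the sulfonyl azide, and the furofuran and the TIPS ethers are stable to this base.

**Step 18**
Reactants: 27 aryldiazoacetate
Product: 28 methyl (2S,3R)-7-methoxy-2-[3-methoxy-4-(triisopropylsilyloxy)phenyl]-5-{(1S,3aS,4S,6aS)-4-[3-methoxy-4-(triisopropylsilyloxy)phenyl]tetrahydro-1H,3H-furo[3,4-c]furan-1-yl}-2,3-dihydrobenzofuran-3-carboxylate (2,3-cis)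
Conditions: Rh2(R-PTTL)4 (dirhodium tetrakis[N-phthaloyl-(R)-tert-leucinate], 2 mol %), toluene (0.01 M), 4 Å MS, −60 °C
Reagents that add atoms: none
Why: Rh2(R-PTTL)4 expels N2 from 27, and the electrophilic donor–acceptor rhodium carbenoid, whose carbon sits on C3a of ring B, takes up a hydrogen of the neighbouring ArCH2–O group in a concerted but asynchronous, hydride-transfer-like three-centre insertion that makes the C2–C3 bond. The closest known reaction type is the enantioselective intramolecular C–H insertion of methyl 2-(2-benzyloxyphenyl)-2-diazoacetates with N-phthaloyl amino acid dirhodium carboxylates, which gives cis-2-aryl-2,3-dihydrobenzofuran-3-carboxylates. The one ring closed, O1–C2–C3–C3a–C7a, forms by 1,5-insertion through a five-membered cyclic transition state (carbenoid C, C3a, C7a, O, benzylic C). C3 (R) is set by the carbenoid face that the phthalimido wall of the catalyst leaves open, and C2 (S) by which of the two diastereotopic benzylic hydrogens can be offered to that face with ring C turned away from the wall, an arrangement that leaves ring C and the ester on the same side, so the cis ester is the kinetic product and is not equilibrated in neutral toluene at −60 °C. The step needs cis over trans, one absolute sense regardless of the remote furofuran centres (hence pure catalyst control), and 1,5-insertion over every other carbenoid pathway. The substrate secures the last point because the reacting C–H is doubly activated (ether oxygen, electron-rich ring C) and held next to the carbenoid, whereas the nearest furofuran benzylic C–H hangs from a ring-B position meta to the carbenoid carbon and cannot be bridged, and dilution disfavours bimolecular insertion or ylide formation.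

**Step 19**
Reactants: 28 cis ester
Product: 29 (2S,3S)-3-hydroxymethyl analogue of 28 (2,3-cis, both phenols still TIPS-protected)
Conditions: iBu2AlH (3.5 equiv), CH2Cl2, −78 °C; Rochelle salt work-up
Reagents that add atoms: none
Why: Ester reduction with a non-basic aluminium hydride at low temperature consumes the intermediate aldehyde faster than C3 can enolise, so the cis relationship is kept, and the descriptor at C3 changes from R to S only through the CIP priorities.

**Step 20**
Reactants: 29 bis-silyl ether
Product: 30 target, 4-[(1S,3aS,4S,6aS)-4-{(2S,3S)-2-(4-hydroxy-3-methoxyphenyl)-3-(hydroxymethyl)-7-methoxy-2,3-dihydrobenzofuran-5-yl}tetrahydro-1H,3H-furo[3,4-c]furan-1-yl]-2-methoxyphenol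
Conditions: Bu4NF, AcOH (1:1), THF, 0 °C
Reagents that add atoms: none
Why: Fluoride desilylation is buffered with acetic acid so that no para-phenoxide persists, since a free phenoxide could open the benzylic C–O bonds through quinone methides and epimerise C2 of the dihydrobenzofuran or the endo furofuran carbons.

**Compound list**

1 | (R)-4-benzyl-1,3-oxazolidin-2-one | O=C1N[C@H](Cc2ccccc2)CO1 | starting material
2 | succinyl chloride | O=C(Cl)CCC(=O)Cl | starting material
3 | N-lithio-(R)-4-benzyl-1,3-oxazolidin-2-one | [Li]N1C(=O)OC[C@H]1Cc1ccccc1 | intermediate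
4 | 1,4-bis[(4R)-4-benzyl-2-oxo-1,3-oxazolidin-3-yl]butane-1,4-dione | O=C(CCC(=O)N1C(=O)OC[C@H]1Cc1ccccc1)N1C(=O)OC[C@H]1Cc1ccccc1 | intermediate
5 | (2S)-2-[(benzyloxy)methyl] derivative of 4 | O=C([C@H](COCc1ccccc1)CC(=O)N1C(=O)OC[C@H]1Cc1ccccc1)N1C(=O)OC[C@H]1Cc1ccccc1 | intermediate
6 | (2S,3S)-2,3-bis[(benzyloxy)methyl] derivative of 4 | O=C([C@H](COCc1ccccc1)[C@@H](COCc1ccccc1)C(=O)N1C(=O)OC[C@H]1Cc1ccccc1)N1C(=O)OC[C@H]1Cc1ccccc1 | intermediate
7 | (2S,3S)-2,3-bis(hydroxymethyl) derivative of 4 | O=C([C@H](CO)[C@@H](CO)C(=O)N1C(=O)OC[C@H]1Cc1ccccc1)N1C(=O)OC[C@H]1Cc1ccccc1 | intermediate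
8 | (3aS,6aS)-tetrahydrofuro[3,4-c]furan-1,4-dione | O=C1OC[C@@H]2[C@H]1COC2=O | intermediate
9 | 4-bromo-2-methoxyphenol | COc1cc(Br)ccc1O | starting material
10 | (4-bromo-2-methoxyphenoxy)triisopropylsilane | COc1cc(Br)ccc1O[Si](C(C)C)(C(C)C)C(C)C | intermediate
11 | [3-methoxy-4-(triisopropylsilyloxy)phenyl]lithium | COc1cc([Li])ccc1O[Si](C(C)C)(C(C)C)C(C)C | intermediate
12 | ring-A hemiketal lactone (3aS,6aS) | COc1cc(C2(O)OC[C@@H]3[C@H]2COC3=O)ccc1O[Si](C(C)C)(C(C)C)C(C)C | intermediate
13 | (3aS,4S,6aS)-endo ring-A furofuranone | COc1cc([C@H]2OC[C@@H]3[C@H]2COC3=O)ccc1O[Si](C(C)C)(C(C)C)C(C)C | intermediate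
14 | vanillin | COc1cc(C=O)ccc1O | starting material
15 | 3-methoxy-4-(triisopropylsilyloxy)benzaldehyde | COc1cc(C=O)ccc1O[Si](C(C)C)(C(C)C)C(C)C | intermediate
16 | [3-methoxy-4-(triisopropylsilyloxy)phenyl]methanol | COc1cc(CO)ccc1O[Si](C(C)C)(C(C)C)C(C)C | intermediate
17 | 1-(allyloxy)-4-bromo-2-methoxybenzene | C=CCOc1ccc(Br)cc1OC | intermediate
18 | 2-allyl-4-bromo-6-methoxyphenol | C=CCc1cc(Br)cc(OC)c1O | intermediate
19 | ring-B/C aryl bromide | C=CCc1cc(Br)cc(OC)c1OCc1ccc(O[Si](C(C)C)(C(C)C)C(C)C)c(OC)c1 | intermediate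
20 | ring-B aryllithium | C=CCc1cc([Li])cc(OC)c1OCc1ccc(O[Si](C(C)C)(C(C)C)C(C)C)c(OC)c1 | intermediate
21 | ring-B hemiketal | COc1cc([C@H]2OC[C@@H]3[C@H]2COC3(O)c2cc(OC)c(OCc3ccc(O[Si](C(C)C)(C(C)C)C(C)C)c(OC)c3)c(CC=C)c2)ccc1O[Si](C(C)C)(C(C)C)C(C)C | intermediate
22 | endo,endo allyl furofuran | COc1cc([C@H]2OC[C@@H]3[C@H]2CO[C@@H]3c2cc(OC)c(OCc3ccc(O[Si](C(C)C)(C(C)C)C(C)C)c(OC)c3)c(CC=C)c2)ccc1O[Si](C(C)C)(C(C)C)C(C)C | intermediate
23 | vicinal diol from 22 (carbinol centre unassigned) | COc1cc([C@H]2OC[C@@H]3[C@H]2CO[C@@H]3c2cc(OC)c(OCc3ccc(O[Si](C(C)C)(C(C)C)C(C)C)c(OC)c3)c(CC(O)CO)c2)ccc1O[Si](C(C)C)(C(C)C)C(C)C | intermediate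
24 | arylacetaldehyde | COc1cc([C@H]2OC[C@@H]3[C@H]2CO[C@@H]3c2cc(OC)c(OCc3ccc(O[Si](C(C)C)(C(C)C)C(C)C)c(OC)c3)c(CC=O)c2)ccc1O[Si](C(C)C)(C(C)C)C(C)C | intermediate
25 | arylacetic acid | COc1cc([C@H]2OC[C@@H]3[C@H]2CO[C@@H]3c2cc(OC)c(OCc3ccc(O[Si](C(C)C)(C(C)C)C(C)C)c(OC)c3)c(CC(=O)O)c2)ccc1O[Si](C(C)C)(C(C)C)C(C)C | intermediate
26 | methyl arylacetate | COc1cc([C@H]2OC[C@@H]3[C@H]2CO[C@@H]3c2cc(OC)c(OCc3ccc(O[Si](C(C)C)(C(C)C)C(C)C)c(OC)c3)c(CC(=O)OC)c2)ccc1O[Si](C(C)C)(C(C)C)C(C)C | intermediate
27 | aryldiazoacetate (key-step precursor) | COc1cc([C@H]2OC[C@@H]3[C@H]2CO[C@@H]3c2cc(OC)c(OCc3ccc(O[Si](C(C)C)(C(C)C)C(C)C)c(OC)c3)c(C(=[N+]=[N-])C(=O)OC)c2)ccc1O[Si](C(C)C)(C(C)C)C(C)C | intermediate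
28 | (2S,3R)-cis dihydrobenzofuran ester (key-step product) | COc1cc([C@H]2OC[C@@H]3[C@H]2CO[C@@H]3c2cc(OC)c3c(c2)[C@@H](C(=O)OC)[C@@H](c2ccc(O[Si](C(C)C)(C(C)C)C(C)C)c(OC)c2)O3)ccc1O[Si](C(C)C)(C(C)C)C(C)C | intermediate
29 | (2S,3S)-cis hydroxymethyl bis-TIPS ether | COc1cc([C@H]2OC[C@@H]3[C@H]2CO[C@@H]3c2cc(OC)c3c(c2)[C@@H](CO)[C@@H](c2ccc(O[Si](C(C)C)(C(C)C)C(C)C)c(OC)c2)O3)ccc1O[Si](C(C)C)(C(C)C)C(C)C | intermediate
30 | CNP0303197.1 | COc1cc([C@H]2OC[C@@H]3[C@H]2CO[C@@H]3c2cc(OC)c3c(c2)[C@@H](CO)[C@@H](c2ccc(O)c(OC)c2)O3)ccc1O | target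

**Step count**

- Total step count: 20.
- Longest linear sequence: 14 steps (1, 2, 3, 5, 6, 12, 13, 14, 15, 16, 17, 18, 19, 20).

**Steps most likely to fail**

**Step 18.**
- What may go wrong: Catalyst control may weaken on the crowded benzyl ether flanked by the 7-methoxy group. This would erode cis selectivity or facial selectivity, and here that shows up as diastereomers. The carbenoid may also be diverted by the Lewis-basic furofuran oxygens or by bimolecular insertion.
- Fallback (sets out from 19, returns at 29): the insertion is moved to the simple aryl bromide, the substrate class on which it is established, and the furofuran is attached afterwards.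
- Bromide 19 is taken through the operations of steps 14 to 17. OsO4/NaIO4 leads through the vicinal diol F1 to the arylacetaldehyde F2. NaClO2 then gives the arylacetic acid F3, TMSCHN2 the methyl ester F4, and p-ABSA/DBU the bromo aryldiazoacetate F5.
- Rh2(R-PTTL)4 in toluene at −60 °C should give the cis bromo ester F6. Its enantiomeric purity can be raised by recrystallisation before any diastereomer problem exists.
- iBu2AlH gives the bromo alcohol F7.
- n-BuLi (2.1 equiv, THF, −78 °C) gives the O,C-dilithio species F8, which adds to furofuranone 13 to give the hemiketal F9.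
- Et3SiH/BF3·OEt2 at −78 °C then leads to 29.

**Step 5.**
- What may go wrong: A second addition may occur at the remaining lactone. Base-induced enolisation of the bis-lactone with β-elimination of carboxylate is also possible, as is epimerisation of the open hydroxy ketone before it is reduced.
- Fallback (sets out from 6, returns at 12): mono-addition is enforced by an anhydride, which leaves an inert carboxylate after one addition.
- LiOH/H2O2 in THF/H2O removes both auxiliaries from 6 to give the diacid F10.
- Ac2O closes it to the trans-disubstituted succinic anhydride F11.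
- Aryllithium 11 (1 equiv, −78 °C) opens either of its homotopic carbonyl groups to give the keto acid F12.
- Hydrogenolysis (H2, Pd/C, EtOAc) frees the dihydroxy keto acid F13, which closes by itself to lactone and hemiketal, that is 12.

**Step 13.**
- What may go wrong: Acid-induced ionisation of the finished benzylic C–O bonds may epimerise an endo aryl group to exo or lead to over-reduction. The PMB-like ring-C benzyl ether may also be lost under BF3·OEt2.
- Fallback (sets out from 21, returns at 22): the Lewis acid is avoided and the ring is closed at the primary carbon instead.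
- Through its open hydroxy ketone form, 21 is reduced with BH3·SMe2 and 2-methyl-CBS-oxazaborolidine (enantiomer chosen for the configuration of F14; reagent control, aryl as the large group) to the (S)-benzylic diol F14.
- TsCl/pyridine at 0 °C sulfonylates only the primary alcohol to give the monotosylate F15.
- NaH in THF closes the tetrahydrofuran by a 5-exo-tet Williamson displacement. This leaves the benzylic C–O bond and its configuration untouched and gives 22.

**Further compounds**
F1 | step 18 | vicinal diol from 19 (carbinol centre unassigned) | OCC(O)Cc1cc(Br)cc(OC)c1OCc1ccc(O[Si](C(C)C)(C(C)C)C(C)C)c(OC)c1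
F2 | step 18 | bromo arylacetaldehyde | O=CCc1cc(Br)cc(OC)c1OCc1ccc(O[Si](C(C)C)(C(C)C)C(C)C)c(OC)c1
F3 | step 18 | bromo arylacetic acid | OC(=O)Cc1cc(Br)cc(OC)c1OCc1ccc(O[Si](C(C)C)(C(C)C)C(C)C)c(OC)c1
F4 | step 18 | methyl bromo arylacetate | COC(=O)Cc1cc(Br)cc(OC)c1OCc1ccc(O[Si](C(C)C)(C(C)C)C(C)C)c(OC)c1
F5 | step 18 | methyl bromo aryldiazoacetate | COC(=O)C(=[N+]=[N-])c1cc(Br)cc(OC)c1OCc1ccc(O[Si](C(C)C)(C(C)C)C(C)C)c(OC)c1
F6 | step 18 | methyl (2S,3R)-5-bromo-7-methoxy-2-[3-methoxy-4-(triisopropylsilyloxy)phenyl]-2,3-dihydrobenzofuran-3-carboxylate (cis) | Brc1cc(OC)c2c(c1)[C@@H](C(=O)OC)[C@@H](c1ccc(O[Si](C(C)C)(C(C)C)C(C)C)c(OC)c1)O2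
F7 | step 18 | (2S,3S)-cis bromo alcohol | Brc1cc(OC)c2c(c1)[C@@H](CO)[C@@H](c1ccc(O[Si](C(C)C)(C(C)C)C(C)C)c(OC)c1)O2
F8 | step 18 | O,C-dilithio species from F7 | [Li]c1cc(OC)c2c(c1)[C@@H](CO[Li])[C@@H](c1ccc(O[Si](C(C)C)(C(C)C)C(C)C)c(OC)c1)O2
F9 | step 18 | hemiketal from F8 and 13 | COc1cc([C@H]2OC[C@@H]3[C@H]2COC3(O)c2cc(OC)c3c(c2)[C@@H](CO)[C@@H](c2ccc(O[Si](C(C)C)(C(C)C)C(C)C)c(OC)c2)O3)ccc1O[Si](C(C)C)(C(C)C)C(C)C
F10 | step 5 | (2S,3S)-2,3-bis[(benzyloxy)methyl]succinic acid | OC(=O)[C@H](COCc1ccccc1)[C@@H](COCc1ccccc1)C(=O)O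
F11 | step 5 | (3S,4S)-3,4-bis[(benzyloxy)methyl]oxolane-2,5-dione | O=C1OC(=O)[C@H](COCc2ccccc2)[C@H]1COCc1ccccc1
F12 | step 5 | (2S,3S)-2,3-bis[(benzyloxy)methyl]-4-[3-methoxy-4-(triisopropylsilyloxy)phenyl]-4-oxobutanoic acid | COc1cc(C(=O)[C@H](COCc2ccccc2)[C@@H](COCc2ccccc2)C(=O)O)ccc1O[Si](C(C)C)(C(C)C)C(C)C
F13 | step 5 | (2S,3S)-2,3-bis(hydroxymethyl) analogue of F12 | COc1cc(C(=O)[C@H](CO)[C@@H](CO)C(=O)O)ccc1O[Si](C(C)C)(C(C)C)C(C)C
F14 | step 13 | (S)-benzylic diol from 21 | COc1cc([C@H]2OC[C@@H]([C@H](O)c3cc(OC)c(OCc4ccc(O[Si](C(C)C)(C(C)C)C(C)C)c(OC)c4)c(CC=C)c3)[C@H]2CO)ccc1O[Si](C(C)C)(C(C)C)C(C)C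
F15 | step 13 | primary monotosylate of F14 | COc1cc([C@H]2OC[C@@H]([C@H](O)c3cc(OC)c(OCc4ccc(O[Si](C(C)C)(C(C)C)C(C)C)c(OC)c4)c(CC=C)c3)[C@H]2COS(=O)(=O)c2ccc(C)cc2)ccc1O[Si](C(C)C)(C(C)C)C(C)C
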